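**Retrosynthetic overview**
Target: (2S,4S)-7,4'-dihydroxyflavan joined through C4 to C8 of (−)-epicatechin; the last step releases it from its hepta-O-benzyl ether by hydrogenolysis.
Key disconnection: the upper pyran ring is opened at C2–C3 and at O1–C8a, giving 4-(benzyloxy)benzaldehyde and a 1,1-diarylethene whose central carbon (future C4) carries ring A as a 4-benzyloxy-2-fluorophenyl group and C8 of penta-O-benzylepicatechin.
Enabling feature: C4 is doubly benzylic, with the 7-oxygen para on the upper ring A and oxygens at both ortho positions and the para position on the epicatechin ring A; the resulting long-lived carbenium ion at C4 makes the alkene CH2 (C3) nucleophilic towards the aldehyde carbon and makes ring carbon C8a (ortho to C4a) electrophilic towards the aldehyde oxygen.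
The diarylethene comes from C8-lithiated penta-O-benzylepicatechin (via regioselective C8 bromination) and 4'-benzyloxy-2'-fluoroacetophenone, by addition and dehydration.
Ring order: all four benzene rings and the epicatechin pyran ring are bought; the upper pyran ring is the only ring formed, in the key step, which also sets C2 and C4.

Key step: step 6

Remark: the target is read as (2S,4S), 2,4-cis, in the upper flavan and (2R,3R) in the lower unit, i.e. (−)-epicatechin; the sense of induction of the chiral catalyst in step 6 cannot be predicted, so the antipode that gives the 2S series is assumed to be chosen.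

**Step 1**
Reactants: 1 (−)-epicatechin
Product: 2 5,7,3',4'-tetra-O-benzyl-(−)-epicatechin
Conditions: BnBr (4.4 equiv), K2CO3, DMF, 0 °C → rt
Reagents that add atoms: benzyl bromide, BrCc1ccccc1
Why: Williamson etherification in which carbonate deprotonates only the four phenols, so the secondary 3-OH stays free and both stereocentres are untouched.

**Step 2**
Reactants: 2 5,7,3',4'-tetra-O-benzyl-(−)-epicatechin
Product: 3 3,5,7,3',4'-penta-O-benzyl-(−)-epicatechin
Conditions: NaH, BnBr, Bu4NI (cat.), DMF, 0 °C → rt
Reagents that add atoms: benzyl bromide, BrCc1ccccc1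
Why: Williamson etherification of the secondary alcohol through its sodium alkoxide; with no free phenol left, C2 cannot epimerise by ring opening, so both stereocentres are kept.

**Step 3**
Reactants: 3 3,5,7,3',4'-penta-O-benzyl-(−)-epicatechin
Product: 4 8-bromo-3,5,7,3',4'-penta-O-benzyl-(−)-epicatechin
Conditions: NBS (1.05 equiv), CH2Cl2, −78 → 0 °C
Reagents that add atoms: N-bromosuccinimide, O=C1CCC(=O)N1Br
Why: Electrophilic aromatic bromination of the phloroglucinol-type ring, which is far more electron-rich than the catechol ring, at C8, the more reactive of its two free positions in 5,7-di-O-alkyl flavans.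

**Step 4**
Reactants: 5 2'-fluoro-4'-hydroxyacetophenone
Product: 6 4'-(benzyloxy)-2'-fluoroacetophenone
Conditions: BnBr, K2CO3, acetone, reflux
Reagents that add atoms: benzyl bromide, BrCc1ccccc1
Why: Williamson etherification of the phenol; the ketone and the aryl fluoride are inert to K2CO3 and BnBr.

**Step 5**
Reactants: 4 8-bromo-3,5,7,3',4'-penta-O-benzyl-(−)-epicatechin; 6 4'-(benzyloxy)-2'-fluoroacetophenone
Product: 9 8-{1-[4-(benzyloxy)-2-fluorophenyl]ethenyl}-3,5,7,3',4'-penta-O-benzyl-(−)-epicatechin (the 1,1-diarylethene), via 8-lithio-penta-O-benzylepicatechin 7 (not isolated), via tertiary carbinol 8 (not isolated)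
Conditions: n-BuLi (1.05 equiv), THF, −78 °C; then 6 premixed with LaCl3·2LiCl, −78 → 0 °C; H2O quench; crude carbinol, PPTS (cat.), PhMe, 60 °C
Reagents that add atoms: none
Why: Bromine–lithium exchange at C8 should outrun benzylic deprotonation at −78 °C, the lanthanum-complexed methyl ketone should undergo 1,2-addition instead of enolisation, and the bis-benzylic tertiary carbinol should lose water (E1) towards the methyl group, its only β-hydrogens; the carbinol centre is destroyed and no stereocentre is formed.

**Step 6**
Reactants: 9 the 1,1-diarylethene; 10 4-(benzyloxy)benzaldehyde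
Product: 13 hepta-O-benzyl ether of the target [(2S,4S)-7-benzyloxy-2-(4-benzyloxyphenyl)chroman-4-yl at C8 of penta-O-benzylepicatechin], via silyloxy carbenium ion 11 (not isolated), via flavan-4-ylium ion 12 (not isolated)
Conditions: 10 (1.2 equiv), chiral confined imidodiphosphorimidate (IDPi, 5 mol%, silylated in situ with allyl-SiEt3, 5 mol%), Et3SiH (1.3 equiv, slow addition), CH2Cl2, −60 → −20 °C
Reagents that add atoms: none
Why: Proposed new method: the silylated chiral ion pair activates 10 as a silyloxocarbenium ion, the CH2 terminus of 9 adds to it (C3–C2, Prins/Mukaiyama-type) to give the doubly benzylic carbenium ion 11, the C2 silyl ether oxygen then attacks the fluorine-bearing ring carbon C8a of this para-benzyloxy-stabilised quinoid cation and fluoride leaves to silicon (O1–C8a), and Et3SiH reduces the resulting flavan-4-ylium ion 12 at C4 and regenerates the silylium catalyst. The closest known reaction types are silylium/IDPi-catalysed enantioselective additions of π-nucleophiles to aromatic aldehydes, the ipso-substitution of ortho-fluoro or ortho-methoxy groups in triarylcarbenium ions by N- and O-nucleophiles (acridinium and xanthylium synthesis), and ionic hydrogenation of benzylic cations with silanes. The pyran ring, the only ring formed, closes by 6-exo-trig addition–elimination at C8a. C2 is set under catalyst control, the confined chiral anion shielding one face of the aldehyde during C–C bond formation (the two remote epicatechin centres give no useful bias), and C4 is set under substrate control by axial hydride delivery to the half-chair ion 12 with the C2 aryl group equatorial, which should place H4 cis to H2 and so the two aryl groups cis (4S). The step needs the alkene CH2, not a benzyloxyarene carbon or the silane, to capture the activated aldehyde, which the high π-nucleophilicity of the oxygen-rich diarylethene should secure. It also needs closure at C8a and not at the other ortho carbon C5, secured by fluorine as the only leaving group, and closure of 11 faster than its reduction, secured by the intramolecular six-ring closure and the slow addition of the silane.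

**Step 7**
Reactants: 13 hepta-O-benzyl ether of the target
Product: 14 CNP0298337.1, (2R,3R)-2-(3,4-dihydroxyphenyl)-8-[(2S,4S)-7-hydroxy-2-(4-hydroxyphenyl)chroman-4-yl]chromane-3,5,7-triol
Conditions: H2 (1 atm), 20% Pd(OH)2/C, THF/MeOH (1:1), rt
Reagents that add atoms: none
Why: Hydrogenolysis of the seven benzyl ethers; the cyclic benzylic C2–O1 bonds of both flavan units and the doubly benzylic C4–H should be cleaved much more slowly than O-benzyl groups, so all four stereocentres are retained.

**Compound list**
1 | (−)-epicatechin | Oc1cc(O)c2c(c1)O[C@H](c1ccc(O)c(O)c1)[C@H](O)C2 | starting material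
2 | 5,7,3',4'-tetra-O-benzyl-(−)-epicatechin | c1c(OCc2ccccc2)cc(OCc2ccccc2)c2c1O[C@H](c1ccc(OCc3ccccc3)c(OCc3ccccc3)c1)[C@H](O)C2 | intermediate
3 | 3,5,7,3',4'-penta-O-benzyl-(−)-epicatechin | c1c(OCc2ccccc2)cc(OCc2ccccc2)c2c1O[C@H](c1ccc(OCc3ccccc3)c(OCc3ccccc3)c1)[C@H](OCc1ccccc1)C2 | intermediate
4 | 8-bromo-3,5,7,3',4'-penta-O-benzyl-(−)-epicatechin | Brc1c(OCc2ccccc2)cc(OCc2ccccc2)c2c1O[C@H](c1ccc(OCc3ccccc3)c(OCc3ccccc3)c1)[C@H](OCc1ccccc1)C2 | intermediate
5 | 2'-fluoro-4'-hydroxyacetophenone | CC(=O)c1ccc(O)cc1F | starting material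
6 | 4'-(benzyloxy)-2'-fluoroacetophenone | CC(=O)c1ccc(OCc2ccccc2)cc1F | intermediate
7 | 8-lithio-3,5,7,3',4'-penta-O-benzyl-(−)-epicatechin | [Li]c1c(OCc2ccccc2)cc(OCc2ccccc2)c2c1O[C@H](c1ccc(OCc3ccccc3)c(OCc3ccccc3)c1)[C@H](OCc1ccccc1)C2 | intermediate (not isolated)
8 | 1-[4-(benzyloxy)-2-fluorophenyl]-1-(penta-O-benzylepicatechin-8-yl)ethanol, both epimers at the carbinol carbon | CC(O)(c1ccc(OCc2ccccc2)cc1F)c1c(OCc2ccccc2)cc(OCc2ccccc2)c2c1O[C@H](c1ccc(OCc3ccccc3)c(OCc3ccccc3)c1)[C@H](OCc1ccccc1)C2 | intermediate (not isolated)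
9 | 8-{1-[4-(benzyloxy)-2-fluorophenyl]ethenyl}-3,5,7,3',4'-penta-O-benzyl-(−)-epicatechin | C=C(c1ccc(OCc2ccccc2)cc1F)c1c(OCc2ccccc2)cc(OCc2ccccc2)c2c1O[C@H](c1ccc(OCc3ccccc3)c(OCc3ccccc3)c1)[C@H](OCc1ccccc1)C2 | intermediate
10 | 4-(benzyloxy)benzaldehyde | O=Cc1ccc(OCc2ccccc2)cc1 | starting material
11 | (3S)-3-[4-(benzyloxy)phenyl]-1-[4-(benzyloxy)-2-fluorophenyl]-1-(penta-O-benzylepicatechin-8-yl)-3-(triethylsilyloxy)propan-1-ylium ion, paired with the catalyst anion | CC[Si](CC)(CC)O[C@@H](C[C+](c1ccc(OCc2ccccc2)cc1F)c1c(OCc2ccccc2)cc(OCc2ccccc2)c2c1O[C@H](c1ccc(OCc3ccccc3)c(OCc3ccccc3)c1)[C@H](OCc1ccccc1)C2)c1ccc(OCc2ccccc2)cc1 | intermediate (not isolated)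
12 | (2S)-7-(benzyloxy)-2-[4-(benzyloxy)phenyl]-4-(penta-O-benzylepicatechin-8-yl)chroman-4-ylium ion, paired with the catalyst anion | c1ccccc1COc1ccc([C@@H]2C[C+](c3c(OCc5ccccc5)cc(OCc5ccccc5)c4c3O[C@H](c3ccc(OCc5ccccc5)c(OCc5ccccc5)c3)[C@H](OCc3ccccc3)C4)c3ccc(OCc5ccccc5)cc3O2)cc1 | intermediate (not isolated)
13 | (2R,3R)-3,5,7-tris(benzyloxy)-2-[3,4-bis(benzyloxy)phenyl]-8-{(2S,4S)-7-(benzyloxy)-2-[4-(benzyloxy)phenyl]chroman-4-yl}chromane | c1ccccc1COc1ccc([C@@H]2C[C@H](c3c(OCc5ccccc5)cc(OCc5ccccc5)c4c3O[C@H](c3ccc(OCc5ccccc5)c(OCc5ccccc5)c3)[C@H](OCc3ccccc3)C4)c3ccc(OCc5ccccc5)cc3O2)cc1 | intermediate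
14 | CNP0298337.1, (2R,3R)-2-(3,4-dihydroxyphenyl)-8-[(2S,4S)-7-hydroxy-2-(4-hydroxyphenyl)chroman-4-yl]chromane-3,5,7-triol | Oc1ccc([C@@H]2C[C@H](c3c(O)cc(O)c4c3O[C@H](c3ccc(O)c(O)c3)[C@H](O)C4)c3ccc(O)cc3O2)cc1 | target

**Step count and risks**
Total steps: 7. Longest linear sequence: 6 (steps 1, 2, 3, 5, 6, 7).

Step 6 (proposed new method) is the riskiest. Enantiofacial control at the aldehyde may be insufficient, the silane may capture the open carbenium ion before the ring closes, or hydride may be delivered to the wrong face of C4. The fallback uses known chemistry, sets out from bromide 4 and returns at 13. Commercial 7-hydroxychromone is benzylated (BnBr, K2CO3) to 7-(benzyloxy)chromone F1. Rhodium(I)/chiral diene-catalysed 1,4-addition of commercial 4-(benzyloxy)phenylboronic acid (Hayashi–Miyaura type) should give (S)-7-(benzyloxy)-2-[4-(benzyloxy)phenyl]chroman-4-one F2, with C2 set by the catalyst. Aryllithium 7, made from 4 as in step 5 and used with LaCl3·2LiCl, adds to the C4 carbonyl to give the tertiary flavan-4-ol F3. Ionic deoxygenation (Et3SiH, CF3CO2H, CH2Cl2, −40 °C) passes through ion 12 and should give 13 with the same axial hydride delivery. In this fallback O1–C8a is bought with the chromone.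

Step 5 is next. The hindered aryllithium may take a proton from the methyl ketone instead of adding, and the electron-rich diarylethene may oligomerise under the acid used for dehydration. The fallback sets out from ketone 6 and bromide 4 and returns at 9. Ketone 6 is condensed with tosylhydrazide (MeOH, 60 °C) to the N-tosylhydrazone F4. Barluenga coupling of F4 with 4 (Pd2(dba)3, XPhos, LiOtBu, dioxane, 100 °C) should give 9 directly through a palladium carbene, migratory insertion and β-hydride elimination, with no organolithium and no acid.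

Step 7 is third. Removal of seven benzyl groups may stall, or prolonged exposure may open the benzylic C2–O1 bonds reductively. The fallback goes from 13 to 14 without hydrogen: Lewis-acid debenzylation with BCl3 and pentamethylbenzene as benzyl cation scavenger (CH2Cl2, −78 °C, then MeOH). It makes no new compound (F0).

**Further compounds**
F1 | step 6 | 7-(benzyloxy)-4H-chromen-4-one | O=c1ccoc2cc(OCc3ccccc3)ccc12
F2 | step 6 | (S)-7-(benzyloxy)-2-[4-(benzyloxy)phenyl]chroman-4-one | O=C1C[C@@H](c2ccc(OCc3ccccc3)cc2)Oc2cc(OCc3ccccc3)ccc12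
F3 | step 6 | (2S)-7-(benzyloxy)-2-[4-(benzyloxy)phenyl]-4-(penta-O-benzylepicatechin-8-yl)chroman-4-ol, either epimer at C4 | OC1(c4c(OCc5ccccc5)cc(OCc5ccccc5)c6c4O[C@H](c4ccc(OCc5ccccc5)c(OCc5ccccc5)c4)[C@H](OCc4ccccc4)C6)C[C@@H](c2ccc(OCc3ccccc3)cc2)Oc2cc(OCc3ccccc3)ccc12
F4 | step 5 | N'-{1-[4-(benzyloxy)-2-fluorophenyl]ethylidene}-4-methylbenzenesulfonohydrazide | CC(=NNS(=O)(=O)c1ccc(C)cc1)c1ccc(OCc2ccccc2)cc1F
F0 | step 7 | none | none
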